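**Assumption:** the SMILES is read as all-trans (1R,2S,3S)-isolariciresinol (tetralin C1 bears the aryl group; 1-aryl/2-CH2OH trans, 2-/3-CH2OH trans).

## Retrosynthetic overview

1. Only the tetralin B-ring is formed in the synthesis, and it is closed last, at the C1–C8a bond.
2. C1–C8a disconnection leads to C2-symmetric (S,S)-secoisolariciresinol. Forward, DDQ converts one of its two homotopic p-hydroxybenzyl units into a p-quinone methide (one ring dearomatised, C2 axis lost), which the other guaiacyl ring captures para to its OMe, setting C1.
3. C2–C3 (the 8–8′ bond) disconnection leads to two identical hydroferulic acid units, joined by oxidative homocoupling of an Evans imide enolate; the (R)-auxiliary sets both centres S.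
4. The monomer comes from ferulic acid by hydrogenation and a one-pot O-pivaloylation/N-acylation; a single LiAlH4 step later removes both auxiliaries and both pivalates.

## Route

**Step 1**
Reactants: 1, ferulic acid ((E)-4-hydroxy-3-methoxycinnamic acid)
Product: 2, hydroferulic acid (3-(4-hydroxy-3-methoxyphenyl)propanoic acid)
Conditions: H2 (1 atm), 10% Pd/C, EtOH, rt
Reagents that add atoms: none
Why: Catalytic hydrogenation of the cinnamate C=C; the arene, phenol and acid are inert under these conditions.

**Step 2**
Reactants: 2, hydroferulic acid; 3, pivaloyl chloride; 4, (R)-4-benzyl-2-oxazolidinone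
Product: 5, (R)-4-benzyl-3-[3-(3-methoxy-4-pivaloyloxyphenyl)propanoyl]oxazolidin-2-one
Conditions: 2 + Et3N (4 equiv) added to PivCl (2.3 equiv), DMAP (5 mol%), THF, 0 °C → rt; then 4 (1.2 equiv), LiCl, rt
Reagents that add atoms: pivaloyl chloride, CC(C)(C)C(=O)Cl; (R)-4-benzyl-2-oxazolidinone, O=C1N[C@H](Cc2ccccc2)CO1
Why: Mixed pivalic anhydride activation followed by LiCl/Et3N N-acylation (Evans auxiliary attachment), with excess PivCl capping the phenol as its pivalate in the same pot; the oxazolidinone attacks the unhindered acyl of the mixed anhydride, and the auxiliary stereocentre is carried in unchanged.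

**Step 3**
Reactants: 5 (two molecules)
Product: 6, (2S,3S)-2,3-bis(3-methoxy-4-pivaloyloxybenzyl)succinyl bis[(R)-4-benzyl-2-oxazolidinone] imide
Conditions: LDA (1.1 equiv), THF, −78 °C; then TiCl4 (1.1 equiv), −78 °C → rt; chromatography/recrystallisation
Reagents that add atoms: none
Why: Oxidative enolate homocoupling: the chelated Z-enolate is oxidised through a Ti(IV) enolate/Ti(III) α-radical, and each α-carbon bonds on the face anti to the 4-benzyl group (same facial sense as Evans alkylation), so the (R)-auxiliary gives S at both new centres; minor diastereomers are separable because the auxiliary is still attached.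

**Step 4**
Reactants: 6
Product: 7, (2S,3S)-2,3-bis(4-hydroxy-3-methoxybenzyl)butane-1,4-diol ((S,S)-secoisolariciresinol)
Conditions: LiAlH4 (excess), THF, 0 °C → rt; Rochelle salt / dilute HCl work-up
Reagents that add atoms: none
Why: Hydride reduction cleaves both N-acyl oxazolidinones to primary alcohols and both aryl pivalates to phenols in one operation; hydride addition outpaces enolisation, so the two stereocentres are untouched.

**Step 5 (key step)**
Reactants: 7
Product: 8, (1R,2S,3S)-7-hydroxy-1-(4-hydroxy-3-methoxyphenyl)-6-methoxy-1,2,3,4-tetrahydronaphthalene-2,3-dimethanol (isolariciresinol, target)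
Conditions: DDQ (0.9 equiv, slow addition), 1,4-dioxane, 10 °C → rt; then TFA (10 equiv), CH2Cl2, 0 °C → rt; aq. NaHCO3; unreacted 7 recycled
Reagents that add atoms: none
Why: DDQ dehydrogenation of a p-alkylphenol to a p-quinone methide, first held reversibly as the lariciresinol-type cyclic ether by the γ-OH, then closed irreversibly under TFA by C6 of the other guaiacyl ring in a six-ring Friedel–Crafts alkylation (biomimetic cyclolignan formation, as in the acid-induced lariciresinol → isolariciresinol rearrangement); chair-like closure with both CH2OH groups and the aryl pseudo-equatorial sets C1 trans to C2, and the product forms only after the oxidant is spent.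

## Compound list

1 | ferulic acid | COc1cc(/C=C/C(=O)O)ccc1O | starting material
2 | hydroferulic acid | COc1cc(CCC(=O)O)ccc1O | intermediate
3 | pivaloyl chloride | CC(C)(C)C(=O)Cl | starting material
4 | (R)-4-benzyl-2-oxazolidinone | O=C1N[C@H](Cc2ccccc2)CO1 | starting material
5 | (R)-4-benzyl-3-[3-(3-methoxy-4-pivaloyloxyphenyl)propanoyl]oxazolidin-2-one | COc1cc(CCC(=O)N2C(=O)OC[C@H]2Cc2ccccc2)ccc1OC(=O)C(C)(C)C | intermediate
6 | (2S,3S)-bis-imide dimer | COc1cc(C[C@H](C(=O)N2C(=O)OC[C@H]2Cc2ccccc2)[C@@H](C(=O)N2C(=O)OC[C@H]2Cc2ccccc2)Cc2ccc(OC(=O)C(C)(C)C)c(OC)c2)ccc1OC(=O)C(C)(C)C | intermediate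
7 | (S,S)-secoisolariciresinol | COc1cc(C[C@H](CO)[C@@H](CO)Cc2ccc(O)c(OC)c2)ccc1O | intermediate
8 | (1R,2S,3S)-isolariciresinol | COc1cc([C@@H]2c3cc(O)c(OC)cc3C[C@H](CO)[C@H]2CO)ccc1O | target

## Totals

Total steps: 5. Longest linear sequence: 5 (4 if catalogue compound 2 is bought instead of made).

## Three steps most likely to fail

1. **Step 5.** The two phenolic benzyl sites are nearly independent, so double oxidation is statistical, and the product itself has oxidisable benzylic C–H bonds; expect partial conversion per pass. Fallback: give up C–H oxidation and bring the benzylic oxygen in with an aldehyde. Aldol of an (S)-β-(4-benzyloxy-3-methoxybenzyl)-γ-butyrolactone enolate with O-benzylvanillin, TFA Friedel–Crafts closure of the benzylic alcohol, then LiAlH4 and hydrogenolysis.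

2. **Step 3.** Yield and diastereoselectivity of the radical dimerisation may be modest, and α-chlorination or simple reprotonation can compete. Fallback: make the 8–8′ bond by stepwise alkylation instead. Evans alkylation of the imide with tert-butyl bromoacetate, reduction and lactonisation to the (S)-β-benzylbutyrolactone, trans-selective enolate alkylation with the second protected benzyl bromide, then LiAlH4 to 7.

3. **Step 2.** The activated phenolic acid can self-condense to oligoesters before the phenol is capped. Fallback: change the protecting-group strategy to a discrete benzyl ether (BnBr/K2CO3 then saponification, acid chloride plus N-lithiated 4), removed by hydrogenolysis after step 4.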